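The ratio of complex with three exchanged to complex with two exchanged rose and fell in the earlier runs, all at 0.25 M, with the charged ratio of incoming to leaving ligand, so I try that ratio as a first guide, knowing that ligand released along the way changes it.

| flask | starting complex | incoming ligand | leaving ligand | remark | time |
|---|---|---|---|---|---|
| midnight | 0.25 M | 1.4 equiv | 1 equiv | run made earlier |  |
| spring | 0.25 M | 2.9 equiv | 1 equiv | run made earlier |  |
| dawn | 0.25 M | 1.5 equiv | 1.6 equiv | run made earlier |  |
| Sunday's | 0.15 M | 2.20 equiv | 1.00 equiv |  | 4.0 d |
| Wednesday's | 1.0 M | 1.50 equiv | 0.330 equiv |  | 4.0 d |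
| Tuesday's | 0.080 M | 1.00 equiv | 4.00 equiv |  | 4.0 d |
| Thursday's | 0.25 M | 1.50 equiv | 1.00 equiv |  | 4.0 d |
| Monday's | 0.080 M | 2.20 equiv | 0.330 equiv |  | 4.0 d |

| run | time / d | complex with two exchanged / % | complex with three exchanged / % |
|---|---|---|---|
| midnight | 0.833 | 0.4 | 0.5 |
| midnight | 1.67 | 2.2 | 0.2 |
| midnight | 2.50 | 2.9 | 0.3 |
| midnight | 3.00 | 4.0 | 1.1 |
| midnight | 4.00 | 5.2 | 1.0 |
| spring | 0.333 | 0.5 | 0.2 |
| spring | 1.04 | 3.0 | 1.7 |
| spring | 1.67 | 6.2 | 2.5 |
| spring | 3.00 | 11.4 | 4.2 |
| spring | 4.00 | 15.1 | 5.8 |
| dawn | 0.333 | 0.2 | 0 |
| dawn | 1.04 | 1.1 | 0.3 |
| dawn | 1.67 | 2.3 | 0.3 |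
| dawn | 3.00 | 5.4 | 0.8 |
| dawn | 4.00 | 6.2 | 0.9 |

(standard deviation of a reading: 0.3 percentage points)

* all flasks from highest to lowest share of complex with two exchanged in all that became complex with two exchanged or complex with three exchanged, at 4.0 d (Sunday's / Wednesday's / Tuesday's / Thursday's / Monday's)
* the same order at 20 h (Sunday's / Wednesday's / Tuesday's / Thursday's / Monday's)
* the share of complex with two exchanged in all that became complex with two exchanged or complex with three exchanged of the flask you put first, at 4.0 d
* the share of complex with two exchanged in all that became complex with two exchanged or complex with three exchanged of the flask you put last, at 4.0 d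

- the earlier runs were read with a standard deviation of 0.3 percentage points

Take the last reading of each earlier run and divide its three-to-two ratio by the charged ratio of incoming to leaving ligand. Midnight gives 0.137, spring 0.132 and dawn 0.155. Their mean, 0.142, is what I call the balance number: three-to-two per unit of charged incoming-to-leaving ratio. It is a reading and carries the scatter. For a flask like those runs, the share of complex with two exchanged is then about one over one plus the balance number times the charged ratio. Elsewhere it is a rough guide, and I do not rank Wednesday's, with 0.330 equiv of leaving ligand charged, or Monday's, with 0.330 equiv, by it: what they release weighs heavily against so small a charge.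

The pace is a separate matter. From midnight to spring the products at the last reading go from 6.20 % to 20.9 %, which reads as order 1.67 in c(incoming ligand).

Now run Tuesday's slowly, as I reckon it. At the start c(incoming ligand) is 0.0800 M and c(leaving ligand) is 0.320 M, a charged ratio of 0.250, the lowest of the flasks. Little can be seen early: spring, far richer in incoming ligand, showed 0.700 % of products at 0.333 d. Through the middle, incoming ligand falls and leaving ligand rises, and both lower the ratio. By the end, if the pace follows c(incoming ligand) to that order, which I assume because the earlier runs all stood at one concentration, Tuesday's holds about 0.528 % of products. Spring's share went from 63.8 % at 1.04 d to 72.2 % at 4.00 d, so I take the two products as moving together, under thermodynamic rather than kinetic control. At the charged ratio, the balance number then puts Tuesday's first, at 96.6 %.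

The forecast gives Tuesday's > Thursday's > Wednesday's > Sunday's > Monday's at the asked time and Tuesday's > Thursday's > Sunday's > Wednesday's > Monday's at the second, with 96 % for its first flask, close to my figure, and 48 % for its last. Its grounds include this: “Released leaving ligand and consumed incoming ligand therefore shift the ratio”.

The simulation gives Tuesday's > Wednesday's > Thursday's > Sunday's > Monday's at the asked time and Tuesday's > Wednesday's > Thursday's > Monday's > Sunday's at the second, with 94.7 % for the first flask and 66.5 % for the last.

    complex with one exchanged + incoming ligand → leaving ligand + complex with two exchanged (k = 0.00628 L mol⁻¹ h⁻¹)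
    starting complex + incoming ligand → leaving ligand + complex with one exchanged (k = 0.119 L mol⁻¹ h⁻¹)
    complex with two exchanged + incoming ligand ⇌ leaving ligand + complex with three exchanged (K = 0.510, k = 0.337 L mol⁻¹ h⁻¹)

Tuesday's stands first, and its share holds 94.7 % with the return of leaving ligand and complex with three exchanged to complex with two exchanged and incoming ligand, but 57.5 % with that return taken away, the largest single effect. The forward step, counted by itself at the charged concentrations, has a half-life of 1.1 d, shorter than the 4.0 d allowed. The balance number at the charged ratio gave Tuesday's 96.6 % against 94.7 %, but it gives Wednesday's 60.8 % against 91.5 %, where leaving ligand stands at 469 % of its charge by 4.00 d. In the same flask with 0.250 equiv of incoming ligand, the charged ratio is 0.0625, and the balance number gives 99.1 %; the computed flask gives 98.7 %.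

The readings come from a simulation from invented constants; noise was put on by code.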